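Assumption: genistein, the reagents used below and the L-fructose-derived Shi ketone (an organocatalyst, the enantiomer of the common D-fructose ketone) are taken as purchasable.

**Retrosynthetic overview**
- C8-prenyl: removed last as an O-to-C relay, in which a C7–O bond to a tert-prenyl group is made and a [3,3] shift carries it to C8 (new one-flask method on the free triol).
- Side-chain carbinol: its C–O bond and (S) configuration come from asymmetric epoxidation of a 6-prenyl group; the tertiary C–O bond of the oxirane is then reduced off.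
- 6-Prenyl: Stille coupling on a 6-iodide that the free 5-OH places at C6; the 5-OH is methylated only afterwards, while 7-OH and 4'-OH ride as MOM ethers.
- Rings: none is built. Ring A, the pyranone ring C and ring B come intact from genistein; the only ring formed is the transient oxirane (made in step 5, opened in step 6).

**Route**

Step 1
Reactants: 1 genistein (5,7-dihydroxy-3-(4-hydroxyphenyl)-4H-chromen-4-one); 2 chloromethyl methyl ether
Product: 3 5-hydroxy-7-(methoxymethoxy)-3-[4-(methoxymethoxy)phenyl]-4H-chromen-4-one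
Conditions: 2 (2.4 equiv), K2CO3 (4 equiv), acetone, 0 °C to rt
Reagents that add atoms: chloromethyl methyl ether (2), COCCl
Why: Williamson-type O-alkylation of the two acidic phenols (7-OH, 4'-OH); the 5-OH is hydrogen-bonded to the C4 carbonyl and stays free.

Step 2
Reactants: 3 5-hydroxy-7-(methoxymethoxy)-3-[4-(methoxymethoxy)phenyl]-4H-chromen-4-one; 4 N-iodosuccinimide
Product: 5 5-hydroxy-6-iodo-7-(methoxymethoxy)-3-[4-(methoxymethoxy)phenyl]-4H-chromen-4-one
Conditions: 4 (1.05 equiv), DMF, rt, dark
Reagents that add atoms: N-iodosuccinimide (4), O=C1CCC(=O)N1I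
Why: Electrophilic aromatic iodination under neutral conditions; the free chelated 5-OH sends the electrophile to its ortho carbon C6 (5-O-alkyl analogues react at C8 instead), and ring B with its capped phenol is too weakly activated to react.

Step 3
Reactants: 5 5-hydroxy-6-iodo-7-(methoxymethoxy)-3-[4-(methoxymethoxy)phenyl]-4H-chromen-4-one; 6 iodomethane
Product: 7 6-iodo-5-methoxy-7-(methoxymethoxy)-3-[4-(methoxymethoxy)phenyl]-4H-chromen-4-one
Conditions: 6 (5 equiv), K2CO3 (3 equiv), DMF, 45 °C
Reagents that add atoms: iodomethane (6), CI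
Why: Williamson O-methylation of the remaining chelated phenol under forcing carbonate conditions; the acetals and the aryl iodide are inert.

Step 4
Reactants: 7 6-iodo-5-methoxy-7-(methoxymethoxy)-3-[4-(methoxymethoxy)phenyl]-4H-chromen-4-one; 8 tributyl(3-methylbut-2-en-1-yl)stannane
Product: 9 5-methoxy-7-(methoxymethoxy)-3-[4-(methoxymethoxy)phenyl]-6-(3-methylbut-2-en-1-yl)-4H-chromen-4-one
Conditions: 8 (1.5 equiv), Pd(PPh3)4 (5 mol%), CuI (10 mol%), DMF, 90 °C
Reagents that add atoms: tributyl(3-methylbut-2-en-1-yl)stannane (8), CCCC[Sn](CCCC)(CCCC)CC=C(C)C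
Why: Stille cross-coupling under neutral conditions that the base-sensitive pyranone tolerates; the allyl group is transferred as the linear prenyl group.

Step 5
Reactants: 9 5-methoxy-7-(methoxymethoxy)-3-[4-(methoxymethoxy)phenyl]-6-(3-methylbut-2-en-1-yl)-4H-chromen-4-one; 10 potassium peroxymonosulfate (KHSO5)
Product: 11 6-{[(2S)-3,3-dimethyloxiran-2-yl]methyl}-5-methoxy-7-(methoxymethoxy)-3-[4-(methoxymethoxy)phenyl]-4H-chromen-4-one
Conditions: 10 (1.4 equiv, as 2KHSO5·KHSO4·K2SO4), L-fructose-derived Shi ketone (30 mol%), K2CO3, Bu4NHSO4 (cat.), MeCN–CH2(OMe)2/aq. Na2B4O7–Na2EDTA buffer (pH 10.5), 0 °C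
Reagents that add atoms: potassium peroxymonosulfate (10), [K+].[O-]S(=O)(=O)OO
Why: Shi asymmetric epoxidation (chiral dioxirane, spiro transition state) of the only electron-rich alkene; the D-fructose ketone gives (R)-epoxides from 2-methylalk-2-enes, so its enantiomer sets the (S) C–O stereocentre.

Step 6
Reactants: 11 6-{[(2S)-3,3-dimethyloxiran-2-yl]methyl}-5-methoxy-7-(methoxymethoxy)-3-[4-(methoxymethoxy)phenyl]-4H-chromen-4-one
Product: 12 6-[(2S)-2-hydroxy-3-methylbutyl]-5-methoxy-7-(methoxymethoxy)-3-[4-(methoxymethoxy)phenyl]-4H-chromen-4-one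
Conditions: Cp2TiCl2 (10 mol%), Mn dust (1.5 equiv), 2,4,6-collidine·HCl (2.5 equiv), cyclohexa-1,4-diene (10 equiv), THF, rt
Reagents that add atoms: none
Why: Nugent–RajanBabu-type titanocene radical epoxide opening in its catalytic form; trivalent titanium cleaves the tertiary C–O bond to the more substituted radical, which takes a hydrogen atom from cyclohexadiene, so the secondary C–O bond keeps its (S) configuration.

Step 7
Reactants: 12 6-[(2S)-2-hydroxy-3-methylbutyl]-5-methoxy-7-(methoxymethoxy)-3-[4-(methoxymethoxy)phenyl]-4H-chromen-4-one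
Product: 13 7-hydroxy-6-[(2S)-2-hydroxy-3-methylbutyl]-3-(4-hydroxyphenyl)-5-methoxy-4H-chromen-4-one
Conditions: 3 M aq. HCl–MeOH (1:5), 50 °C
Reagents that add atoms: none
Why: Acid-catalysed acetal (MOM) cleavage, done before any acid-sensitive ortho-prenylphenol exists; the aryl methyl ether and the non-benzylic carbinol are stable.

Step 8
Reactants: 13 7-hydroxy-6-[(2S)-2-hydroxy-3-methylbutyl]-3-(4-hydroxyphenyl)-5-methoxy-4H-chromen-4-one; 14 tert-butyl 2-methylbut-3-en-2-yl carbonate
Product: 16 7-hydroxy-6-[(2S)-2-hydroxy-3-methylbutyl]-3-(4-hydroxyphenyl)-5-methoxy-8-(3-methylbut-2-en-1-yl)-4H-chromen-4-one (CNP0323282.1), via tert-prenyl ether 15 (not isolated)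
Conditions: 14 (1.1 equiv), Pd(PPh3)4 (3 mol%), THF, 0 °C; then thiol-silica (Pd scavenger), solvent switch to PhMe, Eu(fod)3 (10 mol%), 80 °C
Reagents that add atoms: tert-butyl 2-methylbut-3-en-2-yl carbonate (14), C=CC(C)(C)OC(=O)OC(C)(C)C
Why: Proposed new method: a site-selective O-to-C prenyl relay on an unprotected triol — ionisation of 14 by zerovalent palladium releases tert-butoxide, which deprotonates only the most acidic OH (the 7-OH, a vinylogous acid some 2–3 pKa units below the 4'-OH and about 10 below the alcohol); the ion-paired 7-phenoxide attacks the more substituted terminus of the prenyl–palladium cation to give the tert-prenyl ether 15, and a europium-accelerated aromatic Claisen [3,3] shift then carries the allyl group to C8, the only free ortho carbon, with transposition to the linear prenyl group; the closest known reaction types are palladium-catalysed reverse O-prenylation of simple monophenols with tert-allylic carbonates and the Eu(fod)3-accelerated Claisen rearrangement of aryl allyl ethers, which have not been run as a one-flask relay or with selection among three free hydroxyls.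

**Compound list**
1 | genistein; 5,7-dihydroxy-3-(4-hydroxyphenyl)-4H-chromen-4-one | Oc1cc(O)cc2occ(-c3ccc(O)cc3)c(=O)c12 | starting material
2 | chloromethyl methyl ether | COCCl | starting material
3 | 5-hydroxy-7-(methoxymethoxy)-3-[4-(methoxymethoxy)phenyl]-4H-chromen-4-one | Oc1cc(OCOC)cc2occ(-c3ccc(OCOC)cc3)c(=O)c12 | intermediate
4 | N-iodosuccinimide | O=C1CCC(=O)N1I | starting material
5 | 5-hydroxy-6-iodo-7-(methoxymethoxy)-3-[4-(methoxymethoxy)phenyl]-4H-chromen-4-one | Oc1c(I)c(OCOC)cc2occ(-c3ccc(OCOC)cc3)c(=O)c12 | intermediate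
6 | iodomethane | CI | starting material
7 | 6-iodo-5-methoxy-7-(methoxymethoxy)-3-[4-(methoxymethoxy)phenyl]-4H-chromen-4-one | COc1c(I)c(OCOC)cc2occ(-c3ccc(OCOC)cc3)c(=O)c12 | intermediate
8 | tributyl(3-methylbut-2-en-1-yl)stannane | CCCC[Sn](CCCC)(CCCC)CC=C(C)C | starting material
9 | 5-methoxy-7-(methoxymethoxy)-3-[4-(methoxymethoxy)phenyl]-6-(3-methylbut-2-en-1-yl)-4H-chromen-4-one | COc1c(CC=C(C)C)c(OCOC)cc2occ(-c3ccc(OCOC)cc3)c(=O)c12 | intermediate
10 | potassium peroxymonosulfate (KHSO5) | [K+].[O-]S(=O)(=O)OO | starting material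
11 | 6-{[(2S)-3,3-dimethyloxiran-2-yl]methyl}-5-methoxy-7-(methoxymethoxy)-3-[4-(methoxymethoxy)phenyl]-4H-chromen-4-one | COc1c(C[C@@H]4OC4(C)C)c(OCOC)cc2occ(-c3ccc(OCOC)cc3)c(=O)c12 | intermediate
12 | 6-[(2S)-2-hydroxy-3-methylbutyl]-5-methoxy-7-(methoxymethoxy)-3-[4-(methoxymethoxy)phenyl]-4H-chromen-4-one | COc1c(C[C@H](O)C(C)C)c(OCOC)cc2occ(-c3ccc(OCOC)cc3)c(=O)c12 | intermediate
13 | 7-hydroxy-6-[(2S)-2-hydroxy-3-methylbutyl]-3-(4-hydroxyphenyl)-5-methoxy-4H-chromen-4-one | COc1c(C[C@H](O)C(C)C)c(O)cc2occ(-c3ccc(O)cc3)c(=O)c12 | intermediate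
14 | tert-butyl 2-methylbut-3-en-2-yl carbonate | C=CC(C)(C)OC(=O)OC(C)(C)C | starting material
15 | 6-[(2S)-2-hydroxy-3-methylbutyl]-3-(4-hydroxyphenyl)-5-methoxy-7-[(2-methylbut-3-en-2-yl)oxy]-4H-chromen-4-one | COc1c(C[C@H](O)C(C)C)c(OC(C)(C)C=C)cc2occ(-c3ccc(O)cc3)c(=O)c12 | intermediate
16 | 7-hydroxy-6-[(2S)-2-hydroxy-3-methylbutyl]-3-(4-hydroxyphenyl)-5-methoxy-8-(3-methylbut-2-en-1-yl)-4H-chromen-4-one (CNP0323282.1) | COc1c(C[C@H](O)C(C)C)c(O)c(CC=C(C)C)c2occ(-c3ccc(O)cc3)c(=O)c12 | target

**Count and risks**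
Total steps: 8. Longest linear sequence: 8 (from genistein).

Most likely to fail:

1. Step 8 (the proposed new relay). The risks are competing 4'-O-alkylation, drift to the linear O-prenyl ether by re-ionisation, and an incomplete shift. The fallback uses known chemistry and sets out from 12. N-Iodosuccinimide in DMF iodinates the only free position of ring A, C8 (the site attacked in 5-O-alkyl chromones), to give 8-iodo-6-[(2S)-2-hydroxy-3-methylbutyl]-5-methoxy-7-(methoxymethoxy)-3-[4-(methoxymethoxy)phenyl]-4H-chromen-4-one F1. Stille coupling with 8 (Pd(PPh3)4, CuI, DMF, 90 °C) gives the 8-prenyl bis-MOM ether F2. Mild acid (1 M HCl in MeOH, rt to 40 °C) then removes both MOM groups, and the sequence comes back at 16.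

2. Step 6 (reductive epoxide opening). The tertiary radical can be trapped by a second trivalent titanium and lose a β-hydrogen to give an allylic alcohol, and the chromone carbonyl may be attacked. The fallback sets out from 11 and makes that side reaction the route. Al(O-i-Pr)3 in refluxing PhMe isomerises the epoxide to the allylic alcohol 6-[(2S)-2-hydroxy-3-methylbut-3-en-1-yl]-5-methoxy-7-(methoxymethoxy)-3-[4-(methoxymethoxy)phenyl]-4H-chromen-4-one F3, with the C–O stereocentre untouched. Its 1,1-disubstituted alkene is then hydrogenated with H2 and RhCl(PPh3)3, which leaves the chromone C2=C3 bond alone, and the sequence comes back at 12.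

3. Step 4 (prenyl Stille coupling). The iodide is flanked by two ortho substituents, the allyl group can scramble between its alpha and gamma ends, and protodeiodination can compete. The fallback sets out from 7 and uses a vinyl partner instead. Suzuki coupling with (E)-2-(3-methylbut-1-en-1-yl)-4,4,5,5-tetramethyl-1,3,2-dioxaborolane (Pd(dppf)Cl2, CsF, dioxane, 80 °C) gives the (E)-styrene F4. Shi epoxidation with the fructose-derived ketone (whichever enantiomer delivers the drawn configuration) gives the (2R,3R)-epoxide F5. The titanocene/cyclohexadiene conditions of step 6 then cleave the benzylic C–O bond only. The remaining carbinol is (S), because the former oxirane carbon drops below isopropyl in CIP priority. The sequence comes back at 12 and by-passes steps 5 and 6.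

**Further compounds**
F1 | step 8 | 6-[(2S)-2-hydroxy-3-methylbutyl]-8-iodo-5-methoxy-7-(methoxymethoxy)-3-[4-(methoxymethoxy)phenyl]-4H-chromen-4-one | COc1c(C[C@H](O)C(C)C)c(OCOC)c(I)c2occ(-c3ccc(OCOC)cc3)c(=O)c12
F2 | step 8 | 6-[(2S)-2-hydroxy-3-methylbutyl]-5-methoxy-7-(methoxymethoxy)-3-[4-(methoxymethoxy)phenyl]-8-(3-methylbut-2-en-1-yl)-4H-chromen-4-one | COc1c(C[C@H](O)C(C)C)c(OCOC)c(CC=C(C)C)c2occ(-c3ccc(OCOC)cc3)c(=O)c12
F3 | step 6 | 6-[(2S)-2-hydroxy-3-methylbut-3-en-1-yl]-5-methoxy-7-(methoxymethoxy)-3-[4-(methoxymethoxy)phenyl]-4H-chromen-4-one | COc1c(C[C@H](O)C(C)=C)c(OCOC)cc2occ(-c3ccc(OCOC)cc3)c(=O)c12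
F4 | step 4 | 5-methoxy-7-(methoxymethoxy)-3-[4-(methoxymethoxy)phenyl]-6-[(1E)-3-methylbut-1-en-1-yl]-4H-chromen-4-one | COc1c(/C=C/C(C)C)c(OCOC)cc2occ(-c3ccc(OCOC)cc3)c(=O)c12
F5 | step 4 | 5-methoxy-7-(methoxymethoxy)-3-[4-(methoxymethoxy)phenyl]-6-[(2R,3R)-3-(propan-2-yl)oxiran-2-yl]-4H-chromen-4-one | COc1c([C@H]4O[C@@H]4C(C)C)c(OCOC)cc2occ(-c3ccc(OCOC)cc3)c(=O)c12
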